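Assumption: natural (−)-polygodial, sold as an isolated natural product, is accepted as a commercial starting material; it already has the trans-decalin and the C5, C9 and C10 configurations of the target (drimane numbering is used throughout). The route is a design from known reaction types and has not been run.

**Retrosynthetic overview**
- Target ⇒ di-tert-butyl ester (acidolysis last); the trienoate C2′=C3′ bond ⇒ Horner–Wadsworth–Emmons of a 6β-phosphonoacetate with sorbaldehyde.
- C8 (8β-ester, cis to the 9β-ester) ⇒ α-face hydrogenation of the Δ7 enoate, done after O-acylation so the alcohol is acylated while C8 is still sp2.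
- 6β-O ⇒ α-face hydride reduction of a 7-en-6-one ⇒ allylic C–H oxidation at C6 of the Δ7 diester.
- Diester ⇒ (−)-polygodial by Pinnick oxidation of both aldehydes and tert-butylation.
- No ring is formed in the route: both carbocycles come intact from polygodial.

**Route**

Step 1
Reactants: 1 (−)-polygodial
Product: 2 drim-7-ene-11,12-dioic acid
Conditions: NaClO2, NaH2PO4, 2-methyl-2-butene, t-BuOH/THF/H2O, 0 °C to rt
Reagents that add atoms: sodium chlorite, [Na+].[O-]Cl=O
Why: Pinnick oxidation converts both the enal and the hindered saturated aldehyde to acids under buffered, mildly acidic conditions that neither epimerise C9 nor move the C7=C8 bond, and any lactol (pseudo-acid) form re-opens and is oxidised on.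

Step 2
Reactants: 2 drim-7-ene-11,12-dioic acid
Product: 3 di-tert-butyl drim-7-ene-11,12-dioate
Conditions: tert-butyl 2,2,2-trichloroacetimidate (5 equiv), BF3·OEt2 (cat.), cyclohexane/CH2Cl2, rt
Reagents that add atoms: tert-butyl 2,2,2-trichloroacetimidate, CC(C)(C)OC(=N)C(Cl)(Cl)Cl
Why: Acid-catalysed O-tert-butylation by the imidate (SN1-type transfer of a tert-butyl cation to the carboxyl oxygen) is insensitive to the hindrance of the C9 carboxyl and is base-free, so C9 and the Δ7 position are untouched.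

Step 3
Reactants: 3 di-tert-butyl drim-7-ene-11,12-dioate
Product: 4 di-tert-butyl 6-oxodrim-7-ene-11,12-dioate
Conditions: Rh2(cap)4 (1 mol %), t-BuOOH (70 % aq., 10 equiv), ClCH2CH2Cl, 40 °C
Reagents that add atoms: tert-butyl hydroperoxide, CC(C)(C)OO
Why: Dirhodium caprolactamate/TBHP allylic C–H oxidation (peroxyl-radical H-abstraction, then Kornblum–DeLaMare collapse of the allylic peroxide) should attack the only allylic CH2, C6, because the C9–H is tertiary, neopentyl and deactivated by its ester.

Step 4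
Reactants: 4 di-tert-butyl 6-oxodrim-7-ene-11,12-dioate
Product: 5 di-tert-butyl 6β-hydroxydrim-7-ene-11,12-dioate
Conditions: NaBH4, CeCl3·7H2O, MeOH, −78 to −40 °C
Reagents that add atoms: none
Why: Luche 1,2-reduction: hydride attacks the cerium-activated C6 carbonyl from the α-face because the β-face is blocked by the syn-axial C10 and C4β methyl groups, which sets the 6β (axial) alcohol without conjugate reduction.

Step 5
Reactants: 5 di-tert-butyl 6β-hydroxydrim-7-ene-11,12-dioate; 6 2-(diethoxyphosphoryl)acetic acid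
Product: 7 di-tert-butyl 6β-[2-(diethoxyphosphoryl)acetoxy]drim-7-ene-11,12-dioate
Conditions: DCC, DMAP (cat.), CH2Cl2, 0 °C to rt
Reagents that add atoms: 6 2-(diethoxyphosphoryl)acetic acid, CCOP(=O)(OCC)CC(=O)O
Why: Steglich esterification with a small acid acylates the axial 6β-OH while C8 is still sp2 (only two syn-axial methyls nearby), and C12 sits trans to C6 across the alkene, so no lactone can form.

Step 6
Reactants: 7 di-tert-butyl 6β-[2-(diethoxyphosphoryl)acetoxy]drim-7-ene-11,12-dioate
Product: 8 di-tert-butyl 6β-[2-(diethoxyphosphoryl)acetoxy]-8αH-drimane-11,12-dioate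
Conditions: H2 (4 atm), 5 % Rh/Al2O3, EtOAc, rt
Reagents that add atoms: none
Why: Heterogeneous syn-hydrogenation from the open α-face (the β-face is shielded by the C10 methyl and the 6β-acyloxy group) delivers H-7 and H-8 α and so sets the 8β (axial) ester cis to the 9β ester, and rhodium is chosen to suppress hydrogenolysis of the allylic C6–O bond.

Step 7
Reactants: 8 di-tert-butyl 6β-[2-(diethoxyphosphoryl)acetoxy]-8αH-drimane-11,12-dioate; 9 (2E,4E)-hexa-2,4-dienal
Product: 10 di-tert-butyl 6β-[(2E,4E,6E)-octa-2,4,6-trienoyloxy]-8αH-drimane-11,12-dioate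
Conditions: LiCl, i-Pr2NEt, MeCN, 0 °C to rt
Reagents that add atoms: 9 (2E,4E)-hexa-2,4-dienal, C/C=C/C=C/C=O
Why: Masamune–Roush Horner–Wadsworth–Emmons olefination of the stabilised phosphonate with the dienal forms the new C2′=C3′ bond E-selectively, and the amine base is far too weak to enolise the tert-butyl esters, so the axial C8 centre is not epimerised.

Step 8
Reactants: 10 di-tert-butyl 6β-[(2E,4E,6E)-octa-2,4,6-trienoyloxy]-8αH-drimane-11,12-dioate
Product: 11 (1S,2S,4R,4aS,8aS)-5,5,8a-trimethyl-4-[(2E,4E,6E)-octa-2,4,6-trienoyloxy]decahydronaphthalene-1,2-dicarboxylic acid (CNP0462207.1)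
Conditions: TFA/CH2Cl2 (1:3), 0 °C to rt, then toluene azeotrope
Reagents that add atoms: none
Why: AAL1 acidolysis of both tert-butyl esters (loss of isobutene) frees the diacid without base, so neither the electron-poor trienoate nor the epimerisable axial C8 centre is disturbed.

**Compound list**
1 | (−)-polygodial, (1R,4aS,8aS)-5,5,8a-trimethyl-1,4,4a,5,6,7,8,8a-octahydronaphthalene-1,2-dicarbaldehyde (drim-7-ene-11,12-dial; 5α-H, 9β-CHO, 10β-CH3) | C1C=C(C=O)[C@H](C=O)[C@@]2(C)CCCC(C)(C)[C@H]12 | starting material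
2 | drim-7-ene-11,12-dioic acid (5α-H, 9β-CO2H, 10β-CH3) | C1C=C(C(=O)O)[C@H](C(=O)O)[C@@]2(C)CCCC(C)(C)[C@H]12 | intermediate
3 | di-tert-butyl drim-7-ene-11,12-dioate | C1C=C(C(=O)OC(C)(C)C)[C@H](C(=O)OC(C)(C)C)[C@@]2(C)CCCC(C)(C)[C@H]12 | intermediate
4 | di-tert-butyl 6-oxodrim-7-ene-11,12-dioate | O=C1C=C(C(=O)OC(C)(C)C)[C@H](C(=O)OC(C)(C)C)[C@@]2(C)CCCC(C)(C)[C@H]12 | intermediate
5 | di-tert-butyl 6β-hydroxydrim-7-ene-11,12-dioate | O[C@@H]1C=C(C(=O)OC(C)(C)C)[C@H](C(=O)OC(C)(C)C)[C@@]2(C)CCCC(C)(C)[C@H]12 | intermediate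
6 | 2-(diethoxyphosphoryl)acetic acid (diethylphosphonoacetic acid) | CCOP(=O)(OCC)CC(=O)O | starting material
7 | di-tert-butyl 6β-[2-(diethoxyphosphoryl)acetoxy]drim-7-ene-11,12-dioate | CCOP(=O)(OCC)CC(=O)O[C@@H]1C=C(C(=O)OC(C)(C)C)[C@H](C(=O)OC(C)(C)C)[C@@]2(C)CCCC(C)(C)[C@H]12 | intermediate
8 | di-tert-butyl 6β-[2-(diethoxyphosphoryl)acetoxy]-8αH-drimane-11,12-dioate (8β- and 9β-esters cis) | CCOP(=O)(OCC)CC(=O)O[C@@H]1C[C@H](C(=O)OC(C)(C)C)[C@H](C(=O)OC(C)(C)C)[C@@]2(C)CCCC(C)(C)[C@H]12 | intermediate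
9 | (2E,4E)-hexa-2,4-dienal (sorbaldehyde) | C/C=C/C=C/C=O | starting material
10 | di-tert-butyl 6β-[(2E,4E,6E)-octa-2,4,6-trienoyloxy]-8αH-drimane-11,12-dioate | C/C=C/C=C/C=C/C(=O)O[C@@H]1C[C@H](C(=O)OC(C)(C)C)[C@H](C(=O)OC(C)(C)C)[C@@]2(C)CCCC(C)(C)[C@H]12 | intermediate
11 | (1S,2S,4R,4aS,8aS)-5,5,8a-trimethyl-4-[(2E,4E,6E)-octa-2,4,6-trienoyloxy]decahydronaphthalene-1,2-dicarboxylic acid (6β-acyloxy-8αH-drimane-11,12-dioic acid) | C/C=C/C=C/C=C/C(=O)O[C@@H]1C[C@H](C(=O)O)[C@H](C(=O)O)[C@@]2(C)CCCC(C)(C)[C@H]12 | target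

**Totals**
Total step count: 8. Longest linear sequence: 8 steps (1 to 11).

**Steps most likely to fail, with fallbacks**

Step 3, the allylic oxidation, is the weakest point. The alkene is an electron-poor, hindered enoate, and the C9–H could compete or the product could isomerise. The fallback sets out from 3: Wohl–Ziegler bromination (NBS, cat. AIBN, PhCF3, 80 °C) puts bromine on the allylic C6 from the open α-face and gives di-tert-butyl 6α-bromodrim-7-ene-11,12-dioate F1. A silver-assisted Kornblum oxidation (AgBF4, DMSO, then Et3N) turns this secondary allylic bromide into the enone, and the route is rejoined at 4.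

Step 5, the esterification of the axial 6β-alcohol, may be slow because of the two syn-axial methyl groups. The fallback sets out from 5: acylation with the small and very reactive bromoacetyl bromide (pyridine, CH2Cl2, −20 °C) gives di-tert-butyl 6β-(2-bromoacetoxy)drim-7-ene-11,12-dioate F2. A Michaelis–Arbuzov reaction with triethyl phosphite (neat, 110 °C) then builds the phosphonate and returns to the route at 7.

Step 6, the hydrogenation, may be sluggish at the hindered trisubstituted enoate, may cleave the allylic C6–O bond, or may give the wrong C8 epimer. The fallback sets out from 4 and reduces the alkene before the oxygen at C6 becomes an allylic ester. Hydrogenation of the doubly activated C7=C8 bond (H2, Pd/C, EtOAc, α-face) gives di-tert-butyl 6-oxo-8αH-drimane-11,12-dioate F3. Reduction of the ketone from the α-face (NaBH4, MeOH, −20 °C) gives di-tert-butyl 6β-hydroxy-8αH-drimane-11,12-dioate F4. Esterification of F4 with 6 (DCC, DMAP, CH2Cl2) comes back to the route at 8. The price is acylation of a more hindered alcohol, now with the axial 8β-ester also syn to it.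

**Further compounds**
F1 | step 3 | di-tert-butyl 6α-bromodrim-7-ene-11,12-dioate | Br[C@H]1C=C(C(=O)OC(C)(C)C)[C@H](C(=O)OC(C)(C)C)[C@@]2(C)CCCC(C)(C)[C@H]12
F2 | step 5 | di-tert-butyl 6β-(2-bromoacetoxy)drim-7-ene-11,12-dioate | BrCC(=O)O[C@@H]1C=C(C(=O)OC(C)(C)C)[C@H](C(=O)OC(C)(C)C)[C@@]2(C)CCCC(C)(C)[C@H]12
F3 | step 6 | di-tert-butyl 6-oxo-8αH-drimane-11,12-dioate | O=C1C[C@H](C(=O)OC(C)(C)C)[C@H](C(=O)OC(C)(C)C)[C@@]2(C)CCCC(C)(C)[C@H]12
F4 | step 6 | di-tert-butyl 6β-hydroxy-8αH-drimane-11,12-dioate | O[C@@H]1C[C@H](C(=O)OC(C)(C)C)[C@H](C(=O)OC(C)(C)C)[C@@]2(C)CCCC(C)(C)[C@H]12
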